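Per hour is the unit we want: the flasks below share a charge and a time and differ in temperature, so we set out to compare them through a rate constant.

the same everywhere: starting material 0.050 M

| charge | protic impurity | solid reagent | temperature | remark | time |
|---|---|---|---|---|---|
| oak | 3.4 mM | 0.075 M | −5 °C | run made earlier |  |
| cedar | 7.5 mM | 0.075 M | 38 °C | run made earlier |  |
| teal | 5.00 mM | 0.0750 M | 75 °C |  | 8.0 h |
| amber | 5.00 mM | 0.0750 M | 0 °C |  | 8.0 h |
| ochre | 5.00 mM | 0.0750 M | 50 °C |  | 8.0 h |
| violet | 5.00 mM | 0.0750 M | 25 °C |  | 8.0 h |

| run | time / h | target / % | starting material / % |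
|---|---|---|---|
| oak | 20.0 | 0.4 | 93.1 |
| oak | 72.0 | 0 | 85.3 |
| oak | 120 | 3.9 | 79.7 |
| oak | 192 | 7.9 | 71.0 |
| oak | 240 | 10.0 | 70.1 |
| oak | 288 | 14.1 | 63.4 |
| cedar | 2.50 | 7.6 | 58.9 |
| cedar | 8.00 | 33.5 | 39.7 |
| cedar | 15.0 | 53.2 | 24.1 |
| cedar | 25.0 | 71.8 | 9.0 |
| cedar | 30.0 | 74.1 | 5.3 |
| cedar | 40.0 | 78.6 | 3.7 |

(scatter of a reading: 1 percentage point)

- as a solid, counted per litre of solution: solid reagent
- at the start none of the solid reagent is in solution

- the flask with the highest amount of target, in percent of the starting material charged ("all alike" if they lie within 1.5 percentage points) (teal / amber / ochre / violet / all alike)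
- final target, as a percentage of the starting material charged, in teal
- final target, as a percentage of the starting material charged, in amber
- final target, as a percentage of the starting material charged, in ochre
- final target, as a percentage of the starting material charged, in violet

Take the protic impurity first. If each impurity molecule takes one starting material, it costs the new flasks a share of 10.0%. Cedar's gap at its last reading, 17.7%, stands near cedar's share of 15.0%. We subtract that share and call the remainder, neither starting material nor target, the held amount H. In cedar, H reads 11.8% at 8.00 h and 7.70% at 15.0 h. In oak, with a share of 6.80%, it reads 14.3% at 192 h and 15.7% at 288 h.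

Now the temperature. We freeze everything else and treat H as the source of target, a pseudo-first-order step. Cedar then gives 0.289 h⁻¹ for the exit constant k_x, the target gained per hour over the mean of H. Oak gives 0.00431 h⁻¹. Both are readings and carry the scatter, and together they give an activation energy of 67.8 kJ mol⁻¹. Carried to the new flasks, k_x becomes 0.00752 h⁻¹ in amber, 0.0920 h⁻¹ in violet, 0.764 h⁻¹ in ochre and 4.69 h⁻¹ in teal.

Last, the time. Over 8.0 h, k_x·t is 0.0602 in amber, so we put amber last. In teal it is 37.5, so there target follows H, which neither run shows at that temperature. We therefore leave the top place open, where the forecast does not.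

The forecast names teal: teal 87% (70% to 92%), ochre 65% (48% to 80%), violet 9% (4% to 16%), amber 0.3% (0% to 1.5%). It adds: “Teal is an extrapolation, since an unseen high-temperature loss could lower it.”

The flasks give teal 18.8%, amber 0.0721%, ochre 32.1% and violet 19.1%, so ochre leads.

    starting material ⇌ reactive form (K = 1.63, k = 4.52 × 10⁻⁵ s⁻¹, Ea = 107 kJ mol⁻¹, ΔH = −90.0 kJ mol⁻¹)
    partner + reactive form → target (k = 0.00152 M⁻¹ s⁻¹, Ea = 70.0 kJ mol⁻¹)
    starting material + protic impurity → quenched substrate (k = 0.00213 M⁻¹ s⁻¹, Ea = 47.0 kJ mol⁻¹)
    target → over-reaction product (k = 2.82 × 10⁻⁸ s⁻¹, Ea = 112 kJ mol⁻¹)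
    solid reagent ⇌ partner, rate k5*(cs5 - [partner]) while solid is left; crystals form when [partner] > cs5 (solubility = 20.0 mM, k = 1.60 × 10⁻⁴ s⁻¹)
    (constants at 25 °C)

We take the reactive form for our H. In ochre it stood at 6.64% at 4.00 h and 5.07% at 8.00 h, so a k_x of 0.764 h⁻¹ reckons 18 percentage points over those hours, against 18 points of target plus over-reaction product found. In teal k_x is larger, at 4.69 h⁻¹, but the reactive form stood at 0.700% and 0.583%, so the reckoning gives 12 points, against 13 points found.

The runs were computed with constants of no real substance; noise was put on by code.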